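Start with what is slow in the grey flask, the very flask asked about. It is not the making of target, for starting material already reads 0% at 1.50 min. It is the loss of target, from 82% of the charge there to 57% at 5.00 min.

in all of them: starting material 0.083 M; free enzyme 0.01 mol%

| flask | second substrate | temperature | remark | time |
|---|---|---|---|---|
| grey | 1 equiv | 25 °C | the very flask that is asked about, followed so far |  |
| red | 0.50 equiv | 10 °C | run made earlier |  |
| flask | 1.00 equiv | 25 °C |  | 8.0 min |

| run | time / min | target / % | starting material / % |
|---|---|---|---|
| grey | 0.333 | 34 | 63 |
| grey | 1.00 | 83 | 7 |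
| grey | 1.50 | 82 | 0 |
| grey | 2.50 | 74 | 0 |
| grey | 4.00 | 67 | 4 |
| grey | 5.00 | 57 | 0 |
| red | 0.333 | 19 | 88 |
| red | 0.417 | 14 | 85 |
| red | 0.667 | 22 | 76 |
| red | 1.33 | 46 | 53 |
| red | 2.00 | 66 | 29 |
| red | 3.00 | 93 | 1 |

(standard deviation of a reading: 2 percentage points)

- autumn: at 8.0 min raise the temperature by 15 K, then wait 4.0 min
- midnight: change nothing and wait 4.0 min more
- dusk: at 8.0 min take out 90% of the target then present, then wait 4.0 min
- noon: at 8.0 min add free enzyme, 50.0% of the amount charged, then wait 4.0 min

- what is taken out of target is counted as made
- additions bring no volume worth counting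

- target, in percent of the starting material first charged, at 8.0 min
- the option that brings most further target ("none" if no option brings more than 2 percentage points) (autumn / midnight / dusk / noon / none)
- target present, with what was taken out counted in, in percent of the starting material first charged, after autumn
- target present, with what was taken out counted in, in percent of the starting material first charged, after dusk

So fold the grey readings into one number. Between those two readings target falls at a rate of 0.104 min⁻¹. Multiply that by the time from 1.50 min to 8.0 min and you have 0.675, the loss number (a Damköhler number): the count of e-foldings target has lived through by the asked time. Divide the fraction at 1.50 min by the exponential of this number and my own reckoning gives 41.7% target.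

Is one number enough? From 1.50 min to 2.50 min the rate reads 0.103 min⁻¹, and from 2.50 min to 5.00 min it reads 0.104 min⁻¹, so the two agree. But the readings end at 5.00 min, and this rate cannot tell you whether the loss runs down to zero or stops at a balance. With that doubt, I would name no option.

The forecast says 41% target, best none, 12.5% after autumn and 39.6% after dusk: “With no starting material left, no option can make more target.”

The simulated flask holds 45.0% target, 3.3 percentage points above my figure, and autumn gains 20 points, reaching 64.8%, while dusk reaches 50.1%.

    free enzyme → unfolded enzyme (k = 0.00650 s⁻¹, Ea = 234 kJ mol⁻¹)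
    starting material + free enzyme ⇌ complex A (K = 700 L mol⁻¹, k = 1.70 × 10⁵ L mol⁻¹ s⁻¹, Ea = 21.0 kJ mol⁻¹, ΔH = −30.0 kJ mol⁻¹)
    complex A → free enzyme + target (k = 180 s⁻¹, Ea = 50.0 kJ mol⁻¹)
    second substrate + free enzyme ⇌ complex B (K = 15.0 L mol⁻¹, k = 8.90 × 10⁵ L mol⁻¹ s⁻¹, Ea = 12.0 kJ mol⁻¹, ΔH = −57.0 kJ mol⁻¹)
    complex B → free enzyme + second product (k = 900 s⁻¹, Ea = 53.0 kJ mol⁻¹)
    starting material → uncatalysed product (k = 0.00150 s⁻¹, Ea = 99.0 kJ mol⁻¹)
    target ⇌ isomer of the product (K = 2.70, k = 0.00210 s⁻¹, Ea = 78.0 kJ mol⁻¹, ΔH = −90.0 kJ mol⁻¹)
    (constants at 25 °C)

In this flask starting material stood at 19.6% after 0.800 min and 0% after 4.00 min, and target came through complex A while it lasted. Target then passed into isomer of the product, which holds 50.6% at 8.00 min; the loss number 0.675, read from target's own fall, counts that passage but not the way back from isomer of the product, whose balance constant is 2.7. Carried to the neighbour flask, the same flask read at 30 min, the number becomes 2.96 and gives 4.25% target. That neighbour flask in fact holds 26.3% target beside 69.3% isomer of the product, and at 80.0 min target still stands at 25.8%.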